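**Retrosynthetic overview**
- The pyran ring is made last: orcinol and an (E)-β,β-dialkyl enal are joined by a catalytic asymmetric chromene annulation whose ring-closing C–O bond (oxa-6π) sets the chromene stereocentre.
- The enal comes from a terminal alkyne (syn-carboalumination, hydroxymethylation, allylic oxidation); the diol is masked as a cyclic carbonate.
- The cis-1,2-diol comes from a Sharpless epoxidation of a cyclohexenylmethanol (tertiary C–O bond cis to the side chain) and hydride opening.
- The allylic alcohol comes from an α-methylene ketone (epoxidation, Wharton transposition), itself from a copper-catalysed asymmetric conjugate addition to 4,4-dimethylcyclohex-2-enone, which sets the ring CH.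
- Ring order: the carbocycle is bought; the pyran ring is formed in the last step.

The sense of induction of the new catalyst in step 10 is unknown; the enantiomer that gives the 2S chromene is to be established on the first run.

**Step 1**
Reactants: 1 4,4-dimethylcyclohex-2-en-1-one; 2 (4-bromobut-1-yn-1-yl)trimethylsilane
Product: 6 trimethyl({(3R)-4,4-dimethyl-3-[4-(trimethylsilyl)but-3-yn-1-yl]cyclohex-1-en-1-yl}oxy)silane, via alkylmagnesium bromide 3 (not isolated), via dialkylzinc 4 (not isolated), via zinc enolate 5 (not isolated)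
Conditions: 2, Mg, THF; ZnCl2 (0.5 equiv), then 1,4-dioxane, filter, solvent changed to PhMe; 1, Cu(OTf)2 (2 mol %), (S,R,R)-phosphoramidite L (4 mol %; from (S)-BINOL and bis[(R)-1-phenylethyl]amine, the enantiomer that gives (S)-3-ethylcyclohexanone from cyclohex-2-enone and Et2Zn), −30 °C; TMSOTf, −30 °C → rt
Reagents that add atoms: trimethylsilyl trifluoromethanesulfonate, C[Si](C)(C)OS(=O)(=O)C(F)(F)F
Why: Copper/phosphoramidite-catalysed asymmetric conjugate addition of a dialkylzinc (Feringa reaction, precedented at high ee on this enone with Et2Zn) sets C-3 as R by ligand-controlled attack on one enone face, and O-silylation of the regiodefined zinc enolate stores the enolate position for step 2.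

**Step 2**
Reactants: 6 trimethyl({(3R)-4,4-dimethyl-3-[4-(trimethylsilyl)but-3-yn-1-yl]cyclohex-1-en-1-yl}oxy)silane
Product: 9 (3S)-4,4-dimethyl-2-methylidene-3-[4-(trimethylsilyl)but-3-yn-1-yl]cyclohexan-1-one, via Mannich base 7 (not isolated), via ammonium iodide 8 (not isolated)
Conditions: CH2=NMe2+ I− (Eschenmoser's salt), CH2Cl2, rt; MeI, rt; aq. NaHCO3
Reagents that add atoms: Eschenmoser's salt (N,N-dimethylmethyleneiminium iodide), C=[N+](C)C.[I-]
Why: Mannich reaction of the silyl enol ether places the one-carbon unit on C-2 only, and quaternisation followed by base-induced elimination of trimethylamine (Danishefsky α-methylenation) gives the exocyclic enone without touching C-3, which is not acidic (the descriptor changes from R to S only through CIP priorities).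

**Step 3**
Reactants: 9 (3S)-4,4-dimethyl-2-methylidene-3-[4-(trimethylsilyl)but-3-yn-1-yl]cyclohexan-1-one
Product: 10 (8S)-8-(but-3-yn-1-yl)-7,7-dimethyl-1-oxaspiro[2.5]octan-4-one (epimers at the spiro carbon C-3)
Conditions: 30% H2O2, NaOH, MeOH, 0 °C → rt
Reagents that add atoms: hydrogen peroxide, OO
Why: Weitz–Scheffer nucleophilic epoxidation of the α-methylene ketone, with methoxide cleaving the alkynyl–silicon bond in the same flask; the spiro centre is destroyed in step 4, so its configuration does not matter.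

**Step 4**
Reactants: 10 (8S)-8-(but-3-yn-1-yl)-7,7-dimethyl-1-oxaspiro[2.5]octan-4-one
Product: 12 [(6S)-6-(but-3-yn-1-yl)-5,5-dimethylcyclohex-1-en-1-yl]methanol, via epoxy hydrazone 11 (not isolated)
Conditions: N2H4·H2O (3 equiv), AcOH (cat.), MeOH, 0 °C → rt, Ar
Reagents that add atoms: none
Why: Wharton rearrangement: the epoxy hydrazone opens to a vinyl diazene that loses N2, which removes the ring carbonyl, places the alkene between C-1 and C-2 and frees the primary allylic alcohol.

**Step 5**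
Reactants: 12 [(6S)-6-(but-3-yn-1-yl)-5,5-dimethylcyclohex-1-en-1-yl]methanol
Product: 13 [(1R,2S,6R)-2-(but-3-yn-1-yl)-3,3-dimethyl-7-oxabicyclo[4.1.0]heptan-1-yl]methanol
Conditions: Ti(OiPr)4 (0.2 equiv), D-(−)-DET (0.25 equiv), t-BuOOH, 4 Å MS, CH2Cl2, −20 °C
Reagents that add atoms: tert-butyl hydroperoxide, CC(C)(C)OO
Why: Sharpless asymmetric epoxidation: D-(−)-tartrate delivers oxygen to the alkene face that, for the 6S alcohol, is cis to the side chain (the enantioface that gives 2R,3R epoxides from simple E-allylic alcohols), in line with the cis-selective peracid epoxidation known for α-ionone-type rings, so reagent and substrate control are expected to agree and the tertiary C–O bond is set cis to the chain.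

**Step 6**
Reactants: 13 [(1R,2S,6R)-2-(but-3-yn-1-yl)-3,3-dimethyl-7-oxabicyclo[4.1.0]heptan-1-yl]methanol
Product: 14 (1R,2S)-2-(but-3-yn-1-yl)-1-(hydroxymethyl)-3,3-dimethylcyclohexan-1-ol
Conditions: LiAlH4, THF, 0 °C → rt
Reagents that add atoms: none
Why: Hydride opening of the 2,3-epoxy alcohol can only take place at the secondary carbon C-6 (C-1 is quaternary; trans-diaxial opening), so the tertiary C–O bond and its configuration are kept and the 1,2-diol results.

**Step 7**
Reactants: 14 (1R,2S)-2-(but-3-yn-1-yl)-1-(hydroxymethyl)-3,3-dimethylcyclohexan-1-ol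
Product: 16 (1R,2S)-1-(hydroxymethyl)-2-[(3E)-5-hydroxy-3-methylpent-3-en-1-yl]-3,3-dimethylcyclohexan-1-ol, via alkenylalane 15 (not isolated)
Conditions: AlMe3 (5 equiv), Cp2ZrCl2 (0.25 equiv), CH2Cl2, 0 °C → rt; evaporate; n-BuLi, THF, −78 °C; (CH2O)n, −78 °C → rt; aq. Rochelle salt
Reagents that add atoms: trimethylaluminium, C[Al](C)C; paraformaldehyde (as formaldehyde), C=O
Why: Negishi zirconium-catalysed carboalumination adds methyl and aluminium syn across the terminal alkyne with methyl on the internal carbon, and the derived alanate reacts with formaldehyde with retention, so the (E)-allylic alcohol forms as one geometric isomer while the diol is carried as its aluminium alkoxide.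

**Step 8**
Reactants: 16 (1R,2S)-1-(hydroxymethyl)-2-[(3E)-5-hydroxy-3-methylpent-3-en-1-yl]-3,3-dimethylcyclohexan-1-ol
Product: 17 (2E)-5-[(1S,2R)-2-hydroxy-2-(hydroxymethyl)-6,6-dimethylcyclohexyl]-3-methylpent-2-enal
Conditions: MnO2 (15 equiv), CH2Cl2, rt
Reagents that add atoms: none
Why: MnO2 oxidises only the allylic alcohol (the saturated primary and the tertiary hydroxyl are inert) and leaves the E geometry intact.

**Step 9**
Reactants: 17 (2E)-5-[(1S,2R)-2-hydroxy-2-(hydroxymethyl)-6,6-dimethylcyclohexyl]-3-methylpent-2-enal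
Product: 18 (2E)-5-[(5R,6S)-7,7-dimethyl-2-oxo-1,3-dioxaspiro[4.5]decan-6-yl]-3-methylpent-2-enal
Conditions: CDI (1.5 equiv), DMAP (0.1 equiv), PhMe, 60 °C
Reagents that add atoms: 1,1′-carbonyldiimidazole, O=C(n1ccnc1)n1ccnc1
Why: Acyl transfer to the primary hydroxyl and 5-exo closure onto the tertiary hydroxyl give the acid-stable cyclic carbonate, which keeps the diol from forming acetals with the enal or trapping the cationic intermediate in step 10.

**Step 10**
Reactants: 18 (2E)-5-[(5R,6S)-7,7-dimethyl-2-oxo-1,3-dioxaspiro[4.5]decan-6-yl]-3-methylpent-2-enal; 19 orcinol (5-methylbenzene-1,3-diol)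
Product: 22 (1R,2S)-2-{2-[(2S)-5-hydroxy-2,7-dimethyl-2H-chromen-2-yl]ethyl}-1-(hydroxymethyl)-3,3-dimethylcyclohexan-1-ol, via quinone methide 20 (not isolated), via chromene carbonate 21 (not isolated)
Conditions: 19 (3 equiv), 3,3′-bis(2,4,6-triisopropylphenyl)-H8-BINOL N-triflylphosphoramide (5 mol %; enantiomer as required for the 2S chromene), 5 Å MS, PhMe/MTBE 4:1, −30 °C; then K2CO3, MeOH, rt
Reagents that add atoms: none
Why: Proposed new method: a catalytic enantioselective resorcinol–enal chromene annulation in which the confined chiral N-triflylphosphoramide promotes ortho-hydroxyalkylation at C-2 of orcinol (the position between the two hydroxyls, as in the known amine-salt annulation) and dehydration to the vinyl ortho-quinone methide 20, which stays hydrogen-bonded and ion-paired to the chiral phosphoramidate so that the ring-closing C–O bond (oxa-6π electrocyclisation, equivalently collapse of the contact ion pair) forms from one helical sense of the oxatriene only, and because the fixed E geometry decides which of methyl and chain turns inward this helicity becomes the 2S centre while the remote ring centres play no part; the closest known reactions are the racemic ethylenediammonium diacetate annulation of resorcinols with enals and chiral Brønsted acid contact-ion-pair cyclisations of 2-(hydroxyallyl)phenols to 2H-chromenes, and K2CO3/MeOH then removes the carbonate in the same flask.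

**Compound list**
1 | 4,4-dimethylcyclohex-2-en-1-one | CC1(C)CCC(=O)C=C1 | starting material
2 | (4-bromobut-1-yn-1-yl)trimethylsilane | C[Si](C)(C)C#CCCBr | starting material
3 | bromo[4-(trimethylsilyl)but-3-yn-1-yl]magnesium | C[Si](C)(C)C#CCC[Mg]Br | intermediate
4 | bis[4-(trimethylsilyl)but-3-yn-1-yl]zinc | C[Si](C)(C)C#CCC[Zn]CCC#C[Si](C)(C)C | intermediate
5 | ({(3R)-4,4-dimethyl-3-[4-(trimethylsilyl)but-3-yn-1-yl]cyclohex-1-en-1-yl}oxy)[4-(trimethylsilyl)but-3-yn-1-yl]zinc | C[Si](C)(C)C#CCC[C@H]1C(C)(C)CCC(O[Zn]CCC#C[Si](C)(C)C)=C1 | intermediate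
6 | trimethyl({(3R)-4,4-dimethyl-3-[4-(trimethylsilyl)but-3-yn-1-yl]cyclohex-1-en-1-yl}oxy)silane | C[Si](C)(C)C#CCC[C@H]1C(C)(C)CCC(O[Si](C)(C)C)=C1 | intermediate
7 | (3R)-2-[(dimethylamino)methyl]-4,4-dimethyl-3-[4-(trimethylsilyl)but-3-yn-1-yl]cyclohexan-1-one (C-2 epimers) | C[Si](C)(C)C#CCC[C@H]1C(C)(C)CCC(=O)C1CN(C)C | intermediate
8 | ({(6R)-5,5-dimethyl-2-oxo-6-[4-(trimethylsilyl)but-3-yn-1-yl]cyclohexyl}methyl)trimethylazanium iodide (C-1 epimers) | C[Si](C)(C)C#CCC[C@H]1C(C)(C)CCC(=O)C1C[N+](C)(C)C.[I-] | intermediate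
9 | (3S)-4,4-dimethyl-2-methylidene-3-[4-(trimethylsilyl)but-3-yn-1-yl]cyclohexan-1-one | C[Si](C)(C)C#CCC[C@H]1C(C)(C)CCC(=O)C1=C | intermediate
10 | (8S)-8-(but-3-yn-1-yl)-7,7-dimethyl-1-oxaspiro[2.5]octan-4-one (C-3 epimers) | C#CCC[C@H]1C(C)(C)CCC(=O)C12CO2 | intermediate
11 | hydrazone of (8S)-8-(but-3-yn-1-yl)-7,7-dimethyl-1-oxaspiro[2.5]octan-4-one | C#CCC[C@H]1C(C)(C)CCC(=NN)C12CO2 | intermediate
12 | [(6S)-6-(but-3-yn-1-yl)-5,5-dimethylcyclohex-1-en-1-yl]methanol | C#CCC[C@H]1C(C)(C)CCC=C1CO | intermediate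
13 | [(1R,2S,6R)-2-(but-3-yn-1-yl)-3,3-dimethyl-7-oxabicyclo[4.1.0]heptan-1-yl]methanol | C#CCC[C@H]1C(C)(C)CC[C@H]2O[C@@]12CO | intermediate
14 | (1R,2S)-2-(but-3-yn-1-yl)-1-(hydroxymethyl)-3,3-dimethylcyclohexan-1-ol | C#CCC[C@H]1C(C)(C)CCC[C@]1(O)CO | intermediate
15 | (E)-alkenyl(dimethyl)alane from 14, diol bound as its methylaluminium diolate | C[Al](C)/C=C(\C)CC[C@H]1C(C)(C)CCC[C@]12CO[Al](C)O2 | intermediate
16 | (1R,2S)-1-(hydroxymethyl)-2-[(3E)-5-hydroxy-3-methylpent-3-en-1-yl]-3,3-dimethylcyclohexan-1-ol | OC/C=C(\C)CC[C@H]1C(C)(C)CCC[C@]1(O)CO | intermediate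
17 | (2E)-5-[(1S,2R)-2-hydroxy-2-(hydroxymethyl)-6,6-dimethylcyclohexyl]-3-methylpent-2-enal | O=C/C=C(\C)CC[C@H]1C(C)(C)CCC[C@]1(O)CO | intermediate
18 | (2E)-5-[(5R,6S)-7,7-dimethyl-2-oxo-1,3-dioxaspiro[4.5]decan-6-yl]-3-methylpent-2-enal | O=C/C=C(\C)CC[C@H]1C(C)(C)CCC[C@]12COC(=O)O2 | intermediate
19 | orcinol (5-methylbenzene-1,3-diol) | Cc1cc(O)cc(O)c1 | starting material
20 | (6Z)-5-hydroxy-3-methyl-6-{(2E)-3-methyl-5-[(5R,6S)-7,7-dimethyl-2-oxo-1,3-dioxaspiro[4.5]decan-6-yl]pent-2-en-1-ylidene}cyclohexa-2,4-dien-1-one | CC1=CC(=O)/C(=C\C=C(/C)CC[C@H]2C(C)(C)CCC[C@]23COC(=O)O3)C(O)=C1 | intermediate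
21 | (5R,6S)-6-{2-[(2S)-5-hydroxy-2,7-dimethyl-2H-chromen-2-yl]ethyl}-7,7-dimethyl-1,3-dioxaspiro[4.5]decan-2-one | Cc1cc(O)c2c(c1)O[C@@](C)(CC[C@H]1C(C)(C)CCC[C@]13COC(=O)O3)C=C2 | intermediate
22 | (1R,2S)-2-{2-[(2S)-5-hydroxy-2,7-dimethyl-2H-chromen-2-yl]ethyl}-1-(hydroxymethyl)-3,3-dimethylcyclohexan-1-ol | Cc1cc(O)c2c(c1)O[C@@](C)(CC[C@H]1C(C)(C)CCC[C@]1(O)CO)C=C2 | target

**Step count:** 10 steps in total; longest linear sequence 10 steps (1 → 22), with 2 and 19 entering directly.

**Steps most likely to fail**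

Step 10 (the new annulation). The risks are attack at C-4 instead of C-2 of orcinol (giving the 7-hydroxy-5-methyl isomer), a racemic background closure of free quinone methide, and weak induction. Fallback with known chemistry: setting out from 18 and 19, the established racemic annulation (ethylenediammonium diacetate, PhMe, reflux; condensation at C-2 of the resorcinol and thermal oxa-6π closure) gives 21 together with its C-2 epimer (5R,6S)-6-{2-[(2R)-5-hydroxy-2,7-dimethyl-2H-chromen-2-yl]ethyl}-7,7-dimethyl-1,3-dioxaspiro[4.5]decan-2-one F1 in about equal amounts. The two diastereomers are separated by preparative HPLC on a chiral stationary phase, and 21 is methanolysed (K2CO3, MeOH) to come back at 22.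

Step 4 (Wharton rearrangement). Yields are often moderate, and hydrazine can open the terminal epoxide. Fallback: setting out from 9, Luche reduction (NaBH4, CeCl3·7H2O, MeOH, −20 °C) gives (3S)-4,4-dimethyl-2-methylidene-3-[4-(trimethylsilyl)but-3-yn-1-yl]cyclohexan-1-ol F2 (carbinol epimers). Its hydroxyl is moved to the exocyclic carbon by Ph3SiOReO3-catalysed 1,3-transposition, which gives {(6S)-5,5-dimethyl-6-[4-(trimethylsilyl)but-3-yn-1-yl]cyclohex-1-en-1-yl}methanol F3. K2CO3/MeOH then removes the silyl group and the sequence comes back at 12.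

Step 7 (carboalumination and hydroxymethylation on the free diol). The aluminium diolate may slow the carbometalation or the alanate formation. Fallback: setting out from 14, the diol is protected (2,2-dimethoxypropane, PPTS) as (5R,6S)-6-(but-3-yn-1-yl)-2,2,7,7-tetramethyl-1,3-dioxaspiro[4.5]decane F4. Water-accelerated carboalumination at −20 °C with an iodine quench gives (5R,6S)-6-[(3E)-4-iodo-3-methylbut-3-en-1-yl]-2,2,7,7-tetramethyl-1,3-dioxaspiro[4.5]decane F5. Iodine–lithium exchange (t-BuLi, −78 °C) and formylation with DMF give (2E)-3-methyl-5-[(5R,6S)-2,2,7,7-tetramethyl-1,3-dioxaspiro[4.5]decan-6-yl]pent-2-enal F6, and aqueous acetic acid removes the acetonide to come back at 17.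

**Further compounds**
F1 | step 10 | (5R,6S)-6-{2-[(2R)-5-hydroxy-2,7-dimethyl-2H-chromen-2-yl]ethyl}-7,7-dimethyl-1,3-dioxaspiro[4.5]decan-2-one | Cc1cc(O)c2c(c1)O[C@](C)(CC[C@H]1C(C)(C)CCC[C@]13COC(=O)O3)C=C2
F2 | step 4 | (3S)-4,4-dimethyl-2-methylidene-3-[4-(trimethylsilyl)but-3-yn-1-yl]cyclohexan-1-ol (C-1 epimers) | C[Si](C)(C)C#CCC[C@H]1C(C)(C)CCC(O)C1=C
F3 | step 4 | {(6S)-5,5-dimethyl-6-[4-(trimethylsilyl)but-3-yn-1-yl]cyclohex-1-en-1-yl}methanol | C[Si](C)(C)C#CCC[C@H]1C(C)(C)CCC=C1CO
F4 | step 7 | (5R,6S)-6-(but-3-yn-1-yl)-2,2,7,7-tetramethyl-1,3-dioxaspiro[4.5]decane | C#CCC[C@H]1C(C)(C)CCC[C@]12COC(C)(C)O2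
F5 | step 7 | (5R,6S)-6-[(3E)-4-iodo-3-methylbut-3-en-1-yl]-2,2,7,7-tetramethyl-1,3-dioxaspiro[4.5]decane | I/C=C(\C)CC[C@H]1C(C)(C)CCC[C@]12COC(C)(C)O2
F6 | step 7 | (2E)-3-methyl-5-[(5R,6S)-2,2,7,7-tetramethyl-1,3-dioxaspiro[4.5]decan-6-yl]pent-2-enal | O=C/C=C(\C)CC[C@H]1C(C)(C)CCC[C@]12COC(C)(C)O2
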